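Ring C is disconnected across O1–C2 and C3–C4. The C2–C3 unit with ring B attached is the vinyl group of a 3,5-dioxygenated styrene, while C4, C4a, C8a and O1 come from a fully substituted salicylaldehyde that already carries both prenyl groups. An acid-mediated inverse-demand hetero-Diels–Alder reaction of the derived 4-methoxy ortho-quinone methide forms both bonds, closes ring C, sets C2 under control of a chiral phosphate, and installs C4 at the ketone oxidation level as a methyl ether. The precursors are a 2-hydroxy-4,6-bis(silyloxy)-3,5-diprenylbenzaldehyde and 3,5-bis(triisopropylsilyloxy)styrene; the bulky silyl ethers shield ring B from Friedel–Crafts attack and leave under buffered fluoride at the end.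

Key step: step 5

Assumption: the sense of induction of the chiral acid in step 5 cannot be predicted with certainty; the catalyst enantiomer that favours the (2S) adduct would be chosen by trial, and the route is written for it.

Step 1
Reactants: 1 2,4,6-trihydroxybenzaldehyde; 2 prenyl bromide (1-bromo-3-methylbut-2-ene)
Product: 3 2,4,6-trihydroxy-3,5-bis(3-methylbut-2-enyl)benzaldehyde
Conditions: 2 (2.1 equiv), 10% aq KOH, 0 °C to rt
Reagents that add atoms: none
Why: In water the phloroglucinol phenoxide of 1 reacts as a carbon nucleophile, so SN2 alkylation by prenyl bromide (C-prenylation of an acylphloroglucinol) should take place at C3 and C5, the only free and equally activated ring positions, each adduct rearomatising by tautomerisation.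

Step 2
Reactants: 3 2,4,6-trihydroxy-3,5-bis(3-methylbut-2-enyl)benzaldehyde
Product: 4 4,6-bis(tert-butyldimethylsilyloxy)-2-hydroxy-3,5-bis(3-methylbut-2-enyl)benzaldehyde
Conditions: TBSCl (2.2 equiv), imidazole, DMF, 0 °C to rt
Reagents that add atoms: tert-butyldimethylsilyl chloride, CC(C)(C)[Si](C)(C)Cl
Why: Imidazole-mediated silylation of phenols should take the 4-OH and one of the two equivalent ortho hydroxyls, after which the last hydroxyl is tied up in a hydrogen bond to the formyl oxygen and resists a third silylation (chelation-controlled selective protection).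

Step 3
Reactants: 5 3,5-dihydroxybenzaldehyde
Product: 6 3,5-bis(triisopropylsilyloxy)benzaldehyde
Conditions: TIPSCl (2.3 equiv), imidazole, DMF, rt
Reagents that add atoms: triisopropylsilyl chloride, CC(C)[Si](Cl)(C(C)C)C(C)C
Why: Standard silylation of phenols with a silyl chloride and imidazole converts both unhindered meta hydroxyls, and the aldehyde is inert to these conditions.

Step 4
Reactants: 6 3,5-bis(triisopropylsilyloxy)benzaldehyde
Product: 7 3,5-bis(triisopropylsilyloxy)styrene
Conditions: Ph3PCH3Br (1.3 equiv), KOtBu (1.2 equiv), THF, 0 °C, then 6, 0 °C to rt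
Reagents that add atoms: methyltriphenylphosphonium bromide (reacting as its ylide), C[P+](c1ccccc1)(c1ccccc1)c1ccccc1.[Br-]
Why: Wittig methylenation with the preformed non-stabilised ylide converts the aldehyde into the terminal alkene, and the hindered aryl triisopropylsilyl ethers are not attacked by the ylide at this temperature.

Step 5
Reactants: 4 4,6-bis(tert-butyldimethylsilyloxy)-2-hydroxy-3,5-bis(3-methylbut-2-enyl)benzaldehyde; 7 3,5-bis(triisopropylsilyloxy)styrene
Product: 10 (2S,4S)-5,7-bis(tert-butyldimethylsilyloxy)-4-methoxy-6,8-bis(3-methylbut-2-enyl)-2-[3,5-bis(triisopropylsilyloxy)phenyl]chroman, via dimethyl acetal 8 (not isolated), via oxocarbenium ion 9 (not isolated)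
Conditions: HC(OMe)3 (2 equiv), TRIP [3,3'-bis(2,4,6-triisopropylphenyl)-1,1'-binaphthyl-2,2'-diyl hydrogen phosphate] (10 mol%, the enantiomer that delivers the (2S,4S) adduct), 7 (3 equiv), toluene, 0 °C to rt
Reagents that add atoms: trimethyl orthoformate, COC(OC)OC
Why: Proposed new method: acid-catalysed exchange with the orthoformate turns 4 into acetal 8, whose ionisation gives oxocarbenium ion 9 (the O-protonated 4-methoxy ortho-quinone methide) held to the chiral phosphate through its phenolic O–H; the CH2 terminus of 7 then bonds to C4 while the phenol oxygen closes on the benzylic carbon C2 in a concerted but asynchronous inverse-demand [4+2] cycloaddition, the closest known reaction types being the racemic acid-catalysed three-component synthesis of 2,4-cis-4-methoxyflavans from salicylaldehydes, orthoformates and styrenes and the chiral phosphoric acid catalysed cycloadditions of ortho-quinone methides with activated alkenes. Ring C closes as a six-membered ring in the hetero-Diels–Alder mode, both new bonds forming in one cycloaddition without a separate cyclisation event. C2 is set by the face of ion pair 9 that the 3,3'-aryl groups of the phosphate leave open combined with endo approach of the styrene aryl group, and C4 follows from the same endo transition state (2,4-cis) and is erased later. The step needs endo and facial selectivity together, because an exo adduct formed on the same cation face would carry (2R), and it needs chemoselectivity for the vinyl group: every free CH of ring B lies beside a triisopropylsilyloxy group and is shielded from Friedel–Crafts attack, ring A has no free position, and the congested trisubstituted prenyl alkenes should be outcompeted by the excess of unhindered styrene. The weak acid and low temperature are chosen so that the free phenol of 4 does not cyclise onto its neighbouring prenyl group and the aryl silyl ethers stay in place.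

Step 6
Reactants: 10 (2S,4S)-5,7-bis(tert-butyldimethylsilyloxy)-4-methoxy-6,8-bis(3-methylbut-2-enyl)-2-[3,5-bis(triisopropylsilyloxy)phenyl]chroman
Product: 11 (2S)-5,7-bis(tert-butyldimethylsilyloxy)-6,8-bis(3-methylbut-2-enyl)-2-[3,5-bis(triisopropylsilyloxy)phenyl]chroman-4-ol (mixture of C4 epimers)
Conditions: PPTS (0.2 equiv), THF/H2O 4:1, 40 °C
Reagents that add atoms: water, O
Why: SN1 solvolysis: the benzylic C4–OMe bond should ionise under very mild acid because the cation is stabilised by O1, O5 and O7 of ring A, and water in large excess captures it, while C2, whose ring B carries only meta oxygens, cannot ionise and keeps its configuration.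

Step 7
Reactants: 11 (2S)-5,7-bis(tert-butyldimethylsilyloxy)-6,8-bis(3-methylbut-2-enyl)-2-[3,5-bis(triisopropylsilyloxy)phenyl]chroman-4-ol
Product: 12 (2S)-5,7-bis(tert-butyldimethylsilyloxy)-6,8-bis(3-methylbut-2-enyl)-2-[3,5-bis(triisopropylsilyloxy)phenyl]chroman-4-one
Conditions: Dess–Martin periodinane (1.5 equiv), NaHCO3, CH2Cl2, 0 °C to rt
Reagents that add atoms: none
Why: Dess–Martin oxidation of a secondary benzylic alcohol converts both C4 epimers into one ketone under buffered, non-enolising conditions that leave the prenyl alkenes, the silyl ethers and the C2 stereocentre untouched.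

Step 8
Reactants: 12 (2S)-5,7-bis(tert-butyldimethylsilyloxy)-6,8-bis(3-methylbut-2-enyl)-2-[3,5-bis(triisopropylsilyloxy)phenyl]chroman-4-one
Product: 13 (2S)-5,7-dihydroxy-2-(3,5-dihydroxyphenyl)-6,8-bis(3-methylbut-2-enyl)chroman-4-one (CID26213315)
Conditions: TBAF (4.4 equiv), AcOH (4.8 equiv), THF, 0 °C to rt
Reagents that add atoms: none
Why: Fluoride cleaves all four aryl silyl ethers (Si–O to Si–F exchange with a phenoxide leaving group), the acetic acid buffer keeps the medium from becoming basic enough for the retro-oxa-Michael ring opening that would racemise C2, and no strong acid is present that could cyclise the prenyl groups onto the freed phenols.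

Compound list
1 | 2,4,6-trihydroxybenzaldehyde | O=Cc1c(O)cc(O)cc1O | starting material
2 | prenyl bromide (1-bromo-3-methylbut-2-ene) | CC(C)=CCBr | starting material
3 | 2,4,6-trihydroxy-3,5-bis(3-methylbut-2-enyl)benzaldehyde | O=Cc1c(O)c(CC=C(C)C)c(O)c(CC=C(C)C)c1O | intermediate
4 | 4,6-bis(tert-butyldimethylsilyloxy)-2-hydroxy-3,5-bis(3-methylbut-2-enyl)benzaldehyde | O=Cc1c(O)c(CC=C(C)C)c(O[Si](C)(C)C(C)(C)C)c(CC=C(C)C)c1O[Si](C)(C)C(C)(C)C | intermediate
5 | 3,5-dihydroxybenzaldehyde | O=Cc1cc(O)cc(O)c1 | starting material
6 | 3,5-bis(triisopropylsilyloxy)benzaldehyde | O=Cc1cc(O[Si](C(C)C)(C(C)C)C(C)C)cc(O[Si](C(C)C)(C(C)C)C(C)C)c1 | intermediate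
7 | 3,5-bis(triisopropylsilyloxy)styrene | C=Cc1cc(O[Si](C(C)C)(C(C)C)C(C)C)cc(O[Si](C(C)C)(C(C)C)C(C)C)c1 | intermediate
8 | dimethyl acetal of 4 (not isolated) | COC(OC)c1c(O)c(CC=C(C)C)c(O[Si](C)(C)C(C)(C)C)c(CC=C(C)C)c1O[Si](C)(C)C(C)(C)C | intermediate
9 | O-methyl oxocarbenium ion of 4, the protonated 4-methoxy ortho-quinone methide, as ion pair with the chiral phosphate (not isolated) | C[O+]=Cc1c(O)c(CC=C(C)C)c(O[Si](C)(C)C(C)(C)C)c(CC=C(C)C)c1O[Si](C)(C)C(C)(C)C | intermediate
10 | (2S,4S)-5,7-bis(tert-butyldimethylsilyloxy)-4-methoxy-6,8-bis(3-methylbut-2-enyl)-2-[3,5-bis(triisopropylsilyloxy)phenyl]chroman (2,4-cis) | CC(C)=CCc1c(O[Si](C)(C)C(C)(C)C)c(CC=C(C)C)c2c(c1O[Si](C)(C)C(C)(C)C)[C@@H](OC)C[C@@H](c1cc(O[Si](C(C)C)(C(C)C)C(C)C)cc(O[Si](C(C)C)(C(C)C)C(C)C)c1)O2 | intermediate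
11 | (2S)-5,7-bis(tert-butyldimethylsilyloxy)-6,8-bis(3-methylbut-2-enyl)-2-[3,5-bis(triisopropylsilyloxy)phenyl]chroman-4-ol, mixture of C4 epimers | CC(C)=CCc1c(O[Si](C)(C)C(C)(C)C)c(CC=C(C)C)c2c(c1O[Si](C)(C)C(C)(C)C)C(O)C[C@@H](c1cc(O[Si](C(C)C)(C(C)C)C(C)C)cc(O[Si](C(C)C)(C(C)C)C(C)C)c1)O2 | intermediate
12 | (2S)-5,7-bis(tert-butyldimethylsilyloxy)-6,8-bis(3-methylbut-2-enyl)-2-[3,5-bis(triisopropylsilyloxy)phenyl]chroman-4-one | CC(C)=CCc1c(O[Si](C)(C)C(C)(C)C)c(CC=C(C)C)c2c(c1O[Si](C)(C)C(C)(C)C)C(=O)C[C@@H](c1cc(O[Si](C(C)C)(C(C)C)C(C)C)cc(O[Si](C(C)C)(C(C)C)C(C)C)c1)O2 | intermediate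
13 | (2S)-5,7-dihydroxy-2-(3,5-dihydroxyphenyl)-6,8-bis(3-methylbut-2-enyl)chroman-4-one (CID26213315) | CC(C)=CCc1c(O)c(CC=C(C)C)c2c(c1O)C(=O)C[C@@H](c1cc(O)cc(O)c1)O2 | target

Total steps: 8. Longest linear sequence: 6 steps (steps 1, 2, 5, 6, 7, 8 from 1; equally steps 3, 4, 5, 6, 7, 8 from 5).

Steps most likely to fail

1. Step 5 (proposed new method). The chiral ion pair may discriminate the two faces of cation 9 only weakly, or the exo pathway may compete, so that the adduct would form with little enantiomeric enrichment. Capture of 9 by a prenyl alkene of a second molecule is a further loss channel. The fallback replaces asymmetric catalysis by resolution and uses known reactions only; it sets out from 4 and 7 and comes back at 12. The three-component cycloaddition would be run in its established racemic form with an achiral acid (p-TsOH·H2O or diphenyl phosphate, HC(OMe)3, toluene) to give the racemic 2,4-cis 4-methoxyflavan F1. The same PPTS hydrolysis would give the racemic flavan-4-ol F2, and Dess–Martin oxidation the racemic silyl-protected flavanone F3. Kinetic resolution of F3 by asymmetric transfer hydrogenation (RuCl(p-cymene)[(R,R)-TsDPEN], HCO2H/Et3N, EtOAc, rt), a known way to resolve racemic flavanones, should reduce the (2R)-ketone to the (2R,4R)-cis-flavan-4-ol F4 and leave the (2S)-ketone 12, which would be separated by chromatography and carried into step 8.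

2. Step 1. O-alkylation and over-alkylation to dearomatised gem-diprenyl products may consume most of the material, so that too little 3 would be obtained. The fallback uses O-alkylation followed by a 1,3-shift; it sets out from 1 and 2 and comes back at 3. With K2CO3 in acetone the two non-chelated hydroxyls would be etherified to 2-hydroxy-4,6-bis(3-methylbut-2-enyloxy)benzaldehyde F5. Acidic clay (montmorillonite K10, Al2Si4O10(OH)2·nH2O, CH2Cl2, 0 °C) should then move both prenyl groups from oxygen to the free ring carbons C3 and C5 by the known acid-clay [1,3]-rearrangement of aryl prenyl ethers, giving 3.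

3. Step 6. Loss of a proton from the C4 cation to give the flav-3-ene may outrun capture by water, or the acid needed for ionisation may begin to remove silyl groups. The fallback unmasks the ketone oxidatively instead of solvolytically; it sets out from 10 and comes back at 12, leaving out 11 and step 7 and making no compound outside the list (F0). DDQ in CH2Cl2/H2O at 0 °C should abstract the hydride from the electron-rich C4–H next to the methoxy group, and water would convert the resulting oxocarbenium ion into ketone 12 with loss of methanol. This is the known DDQ oxidation of electron-rich benzylic methyl ethers to carbonyl compounds.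

Further compounds
F1 | step 5 | racemic 2,4-cis-5,7-bis(tert-butyldimethylsilyloxy)-4-methoxy-6,8-bis(3-methylbut-2-enyl)-2-[3,5-bis(triisopropylsilyloxy)phenyl]chroman | CC(C)=CCc1c(O[Si](C)(C)C(C)(C)C)c(CC=C(C)C)c2c(c1O[Si](C)(C)C(C)(C)C)C(OC)CC(c1cc(O[Si](C(C)C)(C(C)C)C(C)C)cc(O[Si](C(C)C)(C(C)C)C(C)C)c1)O2
F2 | step 5 | racemic 5,7-bis(tert-butyldimethylsilyloxy)-6,8-bis(3-methylbut-2-enyl)-2-[3,5-bis(triisopropylsilyloxy)phenyl]chroman-4-ol | CC(C)=CCc1c(O[Si](C)(C)C(C)(C)C)c(CC=C(C)C)c2c(c1O[Si](C)(C)C(C)(C)C)C(O)CC(c1cc(O[Si](C(C)C)(C(C)C)C(C)C)cc(O[Si](C(C)C)(C(C)C)C(C)C)c1)O2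
F3 | step 5 | racemic 5,7-bis(tert-butyldimethylsilyloxy)-6,8-bis(3-methylbut-2-enyl)-2-[3,5-bis(triisopropylsilyloxy)phenyl]chroman-4-one | CC(C)=CCc1c(O[Si](C)(C)C(C)(C)C)c(CC=C(C)C)c2c(c1O[Si](C)(C)C(C)(C)C)C(=O)CC(c1cc(O[Si](C(C)C)(C(C)C)C(C)C)cc(O[Si](C(C)C)(C(C)C)C(C)C)c1)O2
F4 | step 5 | (2R,4R)-5,7-bis(tert-butyldimethylsilyloxy)-6,8-bis(3-methylbut-2-enyl)-2-[3,5-bis(triisopropylsilyloxy)phenyl]chroman-4-ol (2,4-cis) | CC(C)=CCc1c(O[Si](C)(C)C(C)(C)C)c(CC=C(C)C)c2c(c1O[Si](C)(C)C(C)(C)C)[C@H](O)C[C@H](c1cc(O[Si](C(C)C)(C(C)C)C(C)C)cc(O[Si](C(C)C)(C(C)C)C(C)C)c1)O2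
F5 | step 1 | 2-hydroxy-4,6-bis(3-methylbut-2-enyloxy)benzaldehyde | O=Cc1c(O)cc(OCC=C(C)C)cc1OCC=C(C)C
F0 | step 6 | none | none
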